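All constants are assumed; no experiment stands behind them.

The ratio of nucleophile to electrophile is the number to follow here. Each coupling takes one of each, so with decomposition set aside their difference stays fixed, and the logarithm of the ratio falls at the coupling rate constant times that difference. You want the nucleophile charge for this flask:

electrophile 0.014 M; scavenger 4.20 mM; solid base 7.00 mM; time 2.5 d

    nucleophile → decomposition product (k1 = 7.7 × 10⁻⁸ s⁻¹)
    acid set free + free base ⇌ idle adduct, settled at all times (K2 = 230 M⁻¹)
    acid set free + scavenger → scavenged by-product (k3 = 0.63 M⁻¹ s⁻¹)
    nucleophile + acid set free ⇌ protonated nucleophile, settled at all times (K4 = 990 M⁻¹)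
    acid set free + free base ⇌ salt of the base (K5 = 4.6 × 10⁶ M⁻¹, k5 = 0.061 M⁻¹ s⁻¹)
    electrophile + nucleophile → acid set free + target (k6 = 0.0045 M⁻¹ s⁻¹)
    solid base ⇌ free base, rate k7*(cs7 - [free base]) while solid is left; crystals form when [free base] > cs7 (cs7 = 8.5 mM, k7 = 1.4 × 10⁻⁴ s⁻¹)

- the concentration of nucleophile at which the part of the electrophile that has reacted at 2.5 d is just 50%, in M

- acid set free is meant together with its idle adduct
- solid, in amounts per volume of the solution: solid base
- the amount of nucleophile is what is sought; it is there from the start
- at the start none of the solid base is in solution
- run time (flask): 2.5 d

Here is my own reckoning, a ledger for the nucleophile, the limiting reagent. The first entry is the target: the question demands 7.00 mM of coupled nucleophile. With a charge near that, the difference is also about 7.00 mM. Coupling constant times difference times run time, divided by 2.3, gives 2.96, the decades of the run: the powers of ten the ratio loses. This count leaves protonation out of the coupling rate, so it is an estimate with all the uncoupled nucleophile taken as free.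

The second entry is what stays uncoupled. The ratio starts near 0.5 and loses those decades, which against the remaining electrophile leaves 0.00388 mM, free and protonated together. The third entry is decomposition. Per mole coupled it takes the first-order constant over the coupling constant times the electrophile, and summing this while the electrophile falls to 0.5 of its charge gives that ratio of constants times ln(2), or 0.0119 mM. The books close at 7.02 mM.

The forecast gives 0.00703 M, within 0.007 M to 0.0071 M, holding that “the need is essentially stoichiometric”. Its figure lies close to mine.

The simulation gives 0.00702 M, so this flask needs nucleophile at half the electrophile charge, as the forecast said. In this flask the dissolving of solid base was half done at 1.05 h, and 31.6% of the electrophile charged was used by 0.250 d. By 1.25 d the coupling had 98% of its turnover behind it and the scavenger step 99.8%, with 2.10% of the charged nucleophile still free, where 1.48 decades give 1.67%. That count is also what twice the dilution holds at 2.5 d: this flask had used 49.0% at 1.25 d, and the thin flask reached 49.0%.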